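Target at 15 min in birch cannot be read off any earlier run: birch is charged with 1.35 M of partner, more than the 1.1 M of midnight, the highest charge among those runs. From winter to midnight [partner] grows by a factor 3.79 and the target reading by 3.37, with [starting material] held at 1.5 M.

| flask | starting material | partner | remark | time |
|---|---|---|---|---|
| winter | 1.5 M | 0.29 M | run made earlier |  |
| dusk | 1.5 M | 0.57 M | run made earlier |  |
| midnight | 1.5 M | 1.1 M | run made earlier |  |
| ash | 1.5 M | 1.00 M |  | 15 min |
| larch | 1.5 M | 0.400 M |  | 15 min |
| elm | 1.5 M | 0.300 M |  | 15 min |
| maple | 1.5 M | 0.600 M |  | 15 min |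
| birch | 1.5 M | 1.35 M |  | 15 min |

| run | time / min | target / % | starting material / % |
|---|---|---|---|
| winter | 3.00 | 5.2 | 88.0 |
| winter | 6.00 | 9.7 | 85.1 |
| winter | 10.0 | 12.1 | 85.5 |
| winter | 12.0 | 10.2 | 83.0 |
| winter | 15.0 | 10.9 | 82.4 |
| dusk | 1.33 | 8.3 | 87.9 |
| dusk | 4.00 | 14.7 | 79.3 |
| dusk | 8.00 | 18.2 | 73.4 |
| dusk | 10.0 | 19.9 | 68.2 |
| dusk | 15.0 | 20.8 | 66.9 |
| midnight | 1.33 | 13.9 | 79.3 |
| midnight | 2.50 | 20.6 | 68.7 |
| midnight | 4.00 | 27.9 | 59.8 |
| midnight | 8.00 | 35.3 | 50.0 |
| midnight | 15.0 | 36.7 | 42.6 |

(standard deviation of a reading: 1 percentage point)

- the analysis behind the earlier runs scatters by 1 percentage point, standard deviation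
- a reading of starting material is of its free form alone

- the flasks by amount of target, in percent of the starting material charged, highest first, at 15 min (ash / larch / elm / maple / birch)
- the amount of target, in percent of the starting material charged of the flask you put first, at 15 min
- the amount of target, in percent of the starting material charged of the flask you put last, at 15 min

The decision for the next run is what to change, time or partner. Time offers little: midnight's target goes from 35.3% at 8.00 min to 36.7% at 15.0 min, a gain of 1.4 percentage points.

For partner, logarithms turn the two factors above into a slope. Dividing 0.527 by 0.579 gives 0.911, the partner exponent: the change in log target per unit change in log [partner], at fixed [starting material] and time. It is a reading, and each target reading behind it scatters by 1 point. Between dusk and midnight the same slope reads 0.864, which leans the reckoning for birch high.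

Moving up from midnight by 0.0889 in log [partner], birch reckons to 44.2%, a gain larger than the one time offered, so the next run changes partner and keeps the time. Moving up from winter, elm reckons to 11.2%. With a positive exponent, the flasks rank by partner charge.

The forecast gives birch > ash > maple > larch > elm, with birch at 42.5%, lower than this reckoning, and elm at 11.4%, calling birch “least certain, since starting material is getting depleted”.

The flasks give birch > ash > maple > larch > elm, with birch at 42.8% and elm at 11.3%. The reckoning for birch stood 1.4 points high, and the exponent carried from midnight to larch gives 14.6% against its 15.0%.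

    starting material + partner ⇌ target (K = 3.72 M⁻¹, k = 0.00219 M⁻¹ s⁻¹)
    starting material + partner ⇌ isomer of the product (K = 8.42 M⁻¹, k = 9.16 × 10⁻⁴ M⁻¹ s⁻¹)
    partner → decomposition product (k = 4.45 × 10⁻⁷ s⁻¹)

In elm at 15.0 min the selectivity factor of target over isomer of the product, forward rates alone, is 2.4, while the equilibrium constants run the other way, 3.72 M⁻¹ for target and 8.42 M⁻¹ for the isomer. Left to 150 min, birch holds 26.1% target and 47.2% isomer of the product.

(The data are simulated on assumed constants; the scatter is artificial.)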